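The cyclobutane is disconnected across the bond between its carbinol carbon (bearing the ester oxygen and the naphthoquinone) and its gem-dimethyl carbon; these two ring atoms are a ketone carbon and an isopropyl methine in disguise. A Norrish–Yang photocyclisation joins them in one operation: the excited aryl ketone abstracts the tertiary γ-hydrogen and the 1,4-biradical closes the four-membered ring. The precursor is an open-chain α-trifluoroacetamido ketone from D-leucine, whose carboxyl, α, β and γ carbons become the four ring atoms and whose α-stereocentre steers the new carbinol centre before its nitrogen is deleted. The naphthazarin ring pair is completed last from a benzoquinone and a 2,5-disiloxyfuran.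

Key step: step 3

Assumption: the target is handled as the naphthazarin tautomer drawn (side chain on the quinoid ring; the tautomers interconvert freely), and 14 is taken as purchasable (otherwise one step from succinic anhydride, Me3SiCl and Et3N).

Step 1
Reactants: 1 D-leucine
Product: 2 N-trifluoroacetyl-D-leucine
Conditions: CF3CO2Et, Et3N, MeOH, rt; aqueous HCl work-up
Reagents that add atoms: ethyl trifluoroacetate, CCOC(=O)C(F)(F)F
Why: N-acylation of the amino acid salt by aminolysis of an activated ester; the α-stereocentre is not involved and stays (R).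

Step 2
Reactants: 2 N-trifluoroacetyl-D-leucine; 3 1,4-dimethoxybenzene
Product: 5 N-[(2R)-1-(2,5-dimethoxyphenyl)-4-methyl-1-oxopentan-2-yl]-2,2,2-trifluoroacetamide, via N-trifluoroacetyl-D-leucyl chloride 4 (not isolated)
Conditions: (COCl)2, cat. pyridine, CH2Cl2, 0 °C; then 3, AlCl3, CH2Cl2, 0 °C → rt
Reagents that add atoms: none
Why: Friedel–Crafts acylation of an activated arene by an N-trifluoroacetyl α-amino acid chloride, which should hold its configuration because the electron-poor amide resists azlactone formation; all four free positions of 3 are equivalent and the first acyl group deactivates the ring.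

Step 3
Reactants: 5 N-[(2R)-1-(2,5-dimethoxyphenyl)-4-methyl-1-oxopentan-2-yl]-2,2,2-trifluoroacetamide
Product: 6 N-[(1R,2R)-2-(2,5-dimethoxyphenyl)-2-hydroxy-3,3-dimethylcyclobutyl]-2,2,2-trifluoroacetamide (OH and NH cis)
Conditions: hν (350 nm, Pyrex), degassed benzene (0.01 M), 15–20 °C
Reagents that add atoms: none
Why: Norrish–Yang photocyclisation: the excited aryl ketone abstracts the tertiary γ-hydrogen of the isobutyl methine through a six-membered transition state, and the triplet 1,4-hydroxy biradical, after intersystem crossing, couples its ketyl carbon with the dimethyl-bearing radical carbon. The closest known reaction type is the photocyclisation of N-acyl α-amino aryl ketones to 2-amidocyclobutanols. The four-membered ring closes by radical–radical combination of a 1,4-biradical, not by a polar closure. The new carbinol stereocentre is controlled by the leucine α-stereocentre: hydrogen bonding between the ketyl O–H and the amide, together with the preference of the aryl group to sit trans to the amide, should place OH and NH cis, which with the (R)-α-carbon gives the (R)-carbinol. The step needs cyclisation to beat β-scission of the biradical (Norrish type 2 cleavage to isobutene) and γ-abstraction to beat δ-abstraction from the ortho-methoxy group; the α-amido substituent and its hydrogen bond hold the biradical in a gauche geometry with poor overlap for cleavage, and the tertiary γ-C–H is the weakest and best-placed hydrogen. Irradiation at 350 nm should leave the product, which no longer has the ketone chromophore, untouched.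

Step 4
Reactants: 6 N-[(1R,2R)-2-(2,5-dimethoxyphenyl)-2-hydroxy-3,3-dimethylcyclobutyl]-2,2,2-trifluoroacetamide
Product: 7 (1R,4R)-4-amino-1-(2,5-dimethoxyphenyl)-2,2-dimethylcyclobutan-1-ol
Conditions: K2CO3, MeOH/H2O, rt → 45 °C
Reagents that add atoms: none
Why: Mild basic hydrolysis of a trifluoroacetamide, far more labile than an ordinary amide, should free the primary amine without touching the tertiary alcohol or either stereocentre.

Step 5
Reactants: 7 (1R,4R)-4-amino-1-(2,5-dimethoxyphenyl)-2,2-dimethylcyclobutan-1-ol
Product: 9 (1R)-1-(2,5-dimethoxyphenyl)-2,2-dimethylcyclobutan-1-ol, via monoalkyl diazene 8 (not isolated)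
Conditions: N-(benzyloxy)-N-(pivaloyloxy)-4-(trifluoromethyl)benzamide, MeCN, 45 °C
Reagents that add atoms: none
Why: Direct deamination of a primary amine with an anomeric amide (electrophilic N-amination, loss of the benzyl ester to an isodiazene, tautomerisation to the diazene, loss of N2 with hydrogen-atom transfer to the cyclobutyl radical) turns CH–NH2 into CH2; the carbinol stereocentre is not part of the radical, and the nitrogen-bearing stereocentre is erased on purpose.

Step 6
Reactants: 9 (1R)-1-(2,5-dimethoxyphenyl)-2,2-dimethylcyclobutan-1-ol; 10 angelic acid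
Product: 12 (1R)-1-(2,5-dimethoxyphenyl)-2,2-dimethylcyclobutyl (2Z)-2-methylbut-2-enoate, via angelic 2,4,6-trichlorobenzoic anhydride 11 (not isolated)
Conditions: 10, 2,4,6-Cl3C6H2COCl, Et3N, toluene, rt, filter; 9, KN(SiMe3)2, THF, −78 °C, then the filtrate, −78 → 0 °C
Reagents that add atoms: none
Why: Acylation of a hindered tertiary potassium alkoxide by the Yamaguchi-type mixed anhydride of angelic acid, attacked at the less shielded angeloyl carbonyl; the low temperature and the absence of nucleophilic catalysts should keep the Z alkene from isomerising to the tiglate, and the C–O bond at the stereocentre is not broken.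

Step 7
Reactants: 12 (1R)-1-(2,5-dimethoxyphenyl)-2,2-dimethylcyclobutyl (2Z)-2-methylbut-2-enoate
Product: 13 (1R)-1-(3,6-dioxocyclohexa-1,4-dien-1-yl)-2,2-dimethylcyclobutyl (2Z)-2-methylbut-2-enoate
Conditions: (NH4)2Ce(NO3)6, MeCN/H2O, 0 °C, 15 min
Reagents that add atoms: water, O
Why: Oxidative demethylation of a 1,4-dimethoxyarene to the p-benzoquinone by tetravalent cerium (two one-electron oxidations with capture of water and loss of methanol); the electron-poor angelate and the tertiary ester should survive the short, cold reaction.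

Step 8
Reactants: 13 (1R)-1-(3,6-dioxocyclohexa-1,4-dien-1-yl)-2,2-dimethylcyclobutyl (2Z)-2-methylbut-2-enoate; 14 2,5-bis(trimethylsilyloxy)furan
Product: 17 (1R)-1-(5,8-dihydroxy-1,4-dioxo-1,4-dihydronaphthalen-2-yl)-2,2-dimethylcyclobutyl (2Z)-2-methylbut-2-enoate, via oxa-bridged Diels–Alder adduct 15 (not isolated), via dihydronaphthalenetetraone 16 (not isolated)
Conditions: 14 (1.1 equiv), CH2Cl2, −40 °C → rt; then 1 M HCl, THF, rt
Reagents that add atoms: none
Why: Diels–Alder reaction of the unsubstituted quinone double bond (the other is shielded by the quaternary side chain) with the electron-rich 2,5-disiloxyfuran, after which the bridgehead silyl ketals of the 7-oxanorbornene collapse to the ene-tetraone, which enolises twice to the naphthazarin; the sequence is redox-neutral, so the ring pair appears unprotected in its final oxidation state.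

Compound list

1 | D-leucine, (2R)-2-amino-4-methylpentanoic acid | N[C@H](CC(C)C)C(=O)O | starting material
2 | N-trifluoroacetyl-D-leucine, (2R)-4-methyl-2-(2,2,2-trifluoroacetamido)pentanoic acid | FC(F)(F)C(=O)N[C@H](CC(C)C)C(=O)O | intermediate
3 | 1,4-dimethoxybenzene | COc1ccc(OC)cc1 | starting material
4 | N-trifluoroacetyl-D-leucyl chloride, (2R)-4-methyl-2-(2,2,2-trifluoroacetamido)pentanoyl chloride | FC(F)(F)C(=O)N[C@H](CC(C)C)C(Cl)=O | intermediate (not isolated)
5 | N-[(2R)-1-(2,5-dimethoxyphenyl)-4-methyl-1-oxopentan-2-yl]-2,2,2-trifluoroacetamide | FC(F)(F)C(=O)N[C@H](CC(C)C)C(=O)c1cc(OC)ccc1OC | intermediate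
6 | N-[(1R,2R)-2-(2,5-dimethoxyphenyl)-2-hydroxy-3,3-dimethylcyclobutyl]-2,2,2-trifluoroacetamide, OH and NH cis | O[C@]1(c2cc(OC)ccc2OC)[C@H](NC(=O)C(F)(F)F)CC1(C)C | intermediate
7 | (1R,4R)-4-amino-1-(2,5-dimethoxyphenyl)-2,2-dimethylcyclobutan-1-ol | O[C@]1(c2cc(OC)ccc2OC)[C@H](N)CC1(C)C | intermediate
8 | (1R,4R)-4-diazenyl-1-(2,5-dimethoxyphenyl)-2,2-dimethylcyclobutan-1-ol, the monoalkyl diazene | O[C@]1(c2cc(OC)ccc2OC)[C@H](N=N)CC1(C)C | intermediate (not isolated)
9 | (1R)-1-(2,5-dimethoxyphenyl)-2,2-dimethylcyclobutan-1-ol | O[C@]1(c2cc(OC)ccc2OC)CCC1(C)C | intermediate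
10 | angelic acid, (2Z)-2-methylbut-2-enoic acid | C/C=C(/C)C(=O)O | starting material
11 | angelic 2,4,6-trichlorobenzoic anhydride | C/C=C(/C)C(=O)OC(=O)c1c(Cl)cc(Cl)cc1Cl | intermediate (not isolated)
12 | (1R)-1-(2,5-dimethoxyphenyl)-2,2-dimethylcyclobutyl (2Z)-2-methylbut-2-enoate | C/C=C(/C)C(=O)O[C@]1(c2cc(OC)ccc2OC)CCC1(C)C | intermediate
13 | (1R)-1-(3,6-dioxocyclohexa-1,4-dien-1-yl)-2,2-dimethylcyclobutyl (2Z)-2-methylbut-2-enoate | C/C=C(/C)C(=O)O[C@]1(C2=CC(=O)C=CC2=O)CCC1(C)C | intermediate
14 | 2,5-bis(trimethylsilyloxy)furan | C[Si](C)(C)Oc1ccc(O[Si](C)(C)C)o1 | starting material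
15 | oxa-bridged Diels–Alder adduct: 7-oxanorbornene with two bridgehead trimethylsilyloxy groups, fused to the substituted cyclohexenedione (mixture of ring-fusion diastereomers) | C/C=C(/C)C(=O)O[C@]1(C2=CC(=O)C3C(C2=O)C4(O[Si](C)(C)C)C=CC3(O[Si](C)(C)C)O4)CCC1(C)C | intermediate (not isolated)
16 | (1R)-2,2-dimethyl-1-(1,4,5,8-tetraoxo-1,4,4a,5,8,8a-hexahydronaphthalen-2-yl)cyclobutyl (2Z)-2-methylbut-2-enoate | C/C=C(/C)C(=O)O[C@]1(C2=CC(=O)C3C(C2=O)C(=O)C=CC3=O)CCC1(C)C | intermediate (not isolated)
17 | (1R)-1-(5,8-dihydroxy-1,4-dioxo-1,4-dihydronaphthalen-2-yl)-2,2-dimethylcyclobutyl (2Z)-2-methylbut-2-enoate | C/C=C(/C)C(=O)O[C@]1(C2=CC(=O)c3c(O)ccc(O)c3C2=O)CCC1(C)C | target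

Total step count: 8. Longest linear sequence: 8 steps (from D-leucine 1).

Steps most likely to fail

Step 3. The electron-rich aryl ketone has a π,π*-type lowest triplet, so hydrogen abstraction may be slow. The biradical may fragment (Norrish type 2 cleavage, loss of isobutene) instead of closing. Abstraction from the ortho-methoxy group may compete, and the 1,2-induction by the amide may be weak. If the induction ran the other way, L-leucine would lead to the same (R)-carbinol. Fallback: the same bond is closed from a 1,2-diketone, whose biradical cannot fragment without forming a hydroxyketene and whose n,π* triplet lies below the aryl states. It sets out from 1,4-dimethoxybenzene 3. Friedel–Crafts acylation with 4-methylpentanoyl chloride (AlCl3, CH2Cl2, 0 °C) should give 1-(2,5-dimethoxyphenyl)-4-methylpentan-1-one F1. Riley oxidation (SeO2, dioxane/H2O, reflux) should give 1-(2,5-dimethoxyphenyl)-4-methylpentane-1,2-dione F2. Irradiation (420 nm, benzene) should give racemic 2-(2,5-dimethoxyphenyl)-2-hydroxy-3,3-dimethylcyclobutan-1-one F3 by Yang cyclisation. Condensation with TsNHNH2 (MeOH) should give the tosylhydrazone F4, and its reduction with catecholborane followed by NaOAc should give racemic 1-(2,5-dimethoxyphenyl)-2,2-dimethylcyclobutan-1-ol F5. Preparative chiral SFC then gives the (R)-enantiomer, and the fallback comes back to the route at 9.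

Step 6. The alkoxide is flanked by a quaternary carbon and an ortho-substituted arene, so acylation may stall. Base may isomerise the Z alkene to the tiglate, and the electron-rich tertiary benzylic ester may ionise during purification. Fallback: the alkene is built after the ester. It sets out from 9. The potassium alkoxide (KN(SiMe3)2, THF, −78 °C) is acylated with 2-[bis(2,2,2-trifluoroethoxy)phosphoryl]propanoyl chloride to give (1R)-1-(2,5-dimethoxyphenyl)-2,2-dimethylcyclobutyl 2-[bis(2,2,2-trifluoroethoxy)phosphoryl]propanoate F6. Still–Gennari olefination with acetaldehyde (KN(SiMe3)2, 18-crown-6, THF, −78 °C) should set the Z-trisubstituted alkene, and the fallback comes back to the route at 12.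

Step 8. The disiloxyfuran may add to the quinone in a conjugate (Mukaiyama–Michael) sense instead of cycloadding, and the naphthazarin formed may react with a second equivalent of diene. Fallback: a carbocyclic diene followed by oxidation. It sets out from 13. Diels–Alder reaction with (1E,3E)-1,4-bis(trimethylsilyloxy)buta-1,3-diene (toluene, rt → 60 °C) should give (1R)-1-[1,4-dioxo-5,8-bis(trimethylsilyloxy)-1,4,4a,5,8,8a-hexahydronaphthalen-2-yl]-2,2-dimethylcyclobutyl (2Z)-2-methylbut-2-enoate F7. Jones oxidation (CrO3, H2SO4, acetone, 0 °C) removes the silyl groups and oxidises both allylic carbinols. The fallback comes back to the route at 16, which enolises to 17.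

Further compounds

F1 | step 3 | 1-(2,5-dimethoxyphenyl)-4-methylpentan-1-one | COc1ccc(OC)c(c1)C(=O)CCC(C)C
F2 | step 3 | 1-(2,5-dimethoxyphenyl)-4-methylpentane-1,2-dione | COc1ccc(OC)c(c1)C(=O)C(=O)CC(C)C
F3 | step 3 | racemic 2-(2,5-dimethoxyphenyl)-2-hydroxy-3,3-dimethylcyclobutan-1-one | COc1ccc(OC)c(c1)C1(O)C(=O)CC1(C)C
F4 | step 3 | racemic tosylhydrazone of 2-(2,5-dimethoxyphenyl)-2-hydroxy-3,3-dimethylcyclobutan-1-one | COc1ccc(OC)c(c1)C1(O)C(=NNS(=O)(=O)c2ccc(C)cc2)CC1(C)C
F5 | step 3 | racemic 1-(2,5-dimethoxyphenyl)-2,2-dimethylcyclobutan-1-ol | COc1ccc(OC)c(c1)C1(O)CCC1(C)C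
F6 | step 6 | (1R)-1-(2,5-dimethoxyphenyl)-2,2-dimethylcyclobutyl 2-[bis(2,2,2-trifluoroethoxy)phosphoryl]propanoate (both epimers at the phosphonate carbon) | CC(P(=O)(OCC(F)(F)F)OCC(F)(F)F)C(=O)O[C@]1(c2cc(OC)ccc2OC)CCC1(C)C
F7 | step 8 | (1R)-1-[1,4-dioxo-5,8-bis(trimethylsilyloxy)-1,4,4a,5,8,8a-hexahydronaphthalen-2-yl]-2,2-dimethylcyclobutyl (2Z)-2-methylbut-2-enoate (mixture of ring diastereomers) | C/C=C(/C)C(=O)O[C@]1(C2=CC(=O)C3C(C2=O)C(O[Si](C)(C)C)C=CC3O[Si](C)(C)C)CCC1(C)C
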